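The runs were generated by integration from invented constants; noise was put on by code.

Friday's small charge of J ran slowly, and the autumn flask stands at 1.5 mM against 5.0 mM for midnight, so we want a clock that carries across charges.

| flask | J | Q | X | E | Z | remark | time |
|---|---|---|---|---|---|---|---|
| Friday's | 1.8 mM | 0.70 equiv | 0.1 mol% | 0.2 mol% | 20 µM | run made earlier |  |
| Sunday's | 6.1 mM | 0.70 equiv | 0.1 mol% | 0.2 mol% | 20 µM | run made earlier |  |
| Monday's | 5 mM | 0.63 equiv | 0.1 mol% | 0.2 mol% | 20 µM | run made earlier |  |
| midnight | 5.0 mM | 0.700 equiv | 0.1 mol% | 0.2 mol% | 20 µM |  | 4.0 min |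
| autumn | 1.5 mM | 0.470 equiv | 0.1 mol% | 0.2 mol% | 20 µM |  | 15 min |

| run | time / s | L / % |
|---|---|---|
| Friday's | 15.0 | 0.9 |
| Friday's | 30.0 | 2.6 |
| Friday's | 50.0 | 6.0 |
| Friday's | 60.0 | 7.8 |
| Friday's | 80.0 | 11.4 |
| Friday's | 90.0 | 12.7 |
| Friday's | 120 | 17.2 |
| Sunday's | 10.0 | 9.4 |
| Sunday's | 20.0 | 23.9 |
| Sunday's | 30.0 | 34.3 |
| Sunday's | 50.0 | 47.7 |
| Sunday's | 80.0 | 57.4 |
| Sunday's | 90.0 | 59.4 |
| Sunday's | 120 | 63.3 |
| Monday's | 10.0 | 6.1 |
| Monday's | 20.0 | 14.9 |
| Monday's | 30.0 | 23.9 |
| Monday's | 60.0 | 39.7 |
| Monday's | 120 | 53.2 |

(scatter of a reading: 0.3 percentage points)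

- the earlier runs were read with a standard deviation of 0.3 percentage points
- where the amount of J changes, what is given in equivalents or mol% on it follows

- which of the two ends with the higher amount of L, in percent of the J charged ("neither" if they lie within 2 percentage points) (midnight / autumn / neither)
- L at the end, in percent of the J charged, midnight
- L at the end, in percent of the J charged, autumn

Sunday's L bends towards its Q charge, reaching 63.3 % at 120 s against 70 %, and from 30.0 s on its readings go as remaining J times remaining Q, one L per Q. So Q is the limiting reagent and its charge is the ceiling of L. Between Sunday's readings at 30.0 s and 90.0 s that law gives 24.6 s for the turn time, the pseudo-first-order time in which Q loses one natural-log unit while J stands at its charge. Friday's readings give 320 s, which is 13.0 times Sunday's, against 11.5 for the squared ratio of the charges. We therefore scale with the square, taking no lag, and get 36.6 s for midnight and 406 s for autumn.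

Now the two ends. If J stayed at its charge, Q would simply decay on this clock, and L would reach 69.9 % at midnight and 41.9 % in autumn. If J stood from the start at the level its whole Q charge leaves over, the clock would slow by that level, giving 60.2 % and 32.5 %. Under our law J stays between these two levels, so by that law L stays between the figures of each pair, and the full law joins them at 66.8 % and 38.0 %.

The forecast, from “a rate proportional to remaining J times remaining Q”, says midnight, with 65.5 % (62.5 % to 68 %) and 36.5 % (30 % to 41 %). Our two joined figures stand higher than the forecast's.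

The flask gives midnight, with 66.6 % at midnight and 38.1 % in autumn, each inside our pair.

    J + X ⇌ X + D (K = 1.40, k = 26000 /M/s)
    Q + E + D → E + L (k = 1.00 × 10⁶ /M²/s)
    X + Z ⇌ G, settled at all times (K = 76000 /M)

In autumn at 0.611 min, D falls back 5.6 times faster than it goes on. At 15.0 min, which is 2.22 turn times, autumn holds J and D together at 61.9 %, the sum that the J of our law stands for, and 19 % of its Q. The neighbour of autumn charged with 0.120 equiv of Q has the same J charge and so the same 406 s, and its two ends close to 10.3 % and 10.7 %. The computed flask gives 10.5 %, with D at 52.1 %.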